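The target is a 3',6''-linked biflavone. It is traced back to its 3',8''-linked isomer sciadopitysin, because C8 of a 5,7-dialkoxyflavone is the position that electrophilic iodination, and hence Suzuki coupling, reaches directly. The key step opens the pyranone (ring C) of the acacetin half at O1''–C2'' and recloses it through the free 5''-hydroxyl of ring A. In one operation this forms a new O–C2'' bond and a new pyranone ring and moves the aryl group from C8'' to C6''. It exploits the two oxygens (O1'' and 5''-OH) ortho to C4a''; the 5-hydroxy-7-methoxy half can only rearrange degenerately. The precursor has free 5''- and 7''-hydroxyls and three methyl ethers.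

Key step: step 8

Remark: unprimed and singly primed locants refer to the 5-hydroxy-7-methoxyflavone half, doubly and triply primed ones to the acacetin half; the biaryl axis is taken as freely rotating, so no stereochemical element has to be controlled.

Step 1
Reactants: 1 2',6'-dihydroxy-4'-methoxyacetophenone; 2 3-bromo-4-methoxybenzaldehyde
Product: 3 (E)-3-(3-bromo-4-methoxyphenyl)-1-(2,6-dihydroxy-4-methoxyphenyl)prop-2-en-1-one
Conditions: KOH (50% aq), EtOH, rt, 48 h; then aq HCl to pH 3
Reagents that add atoms: none
Why: Claisen–Schmidt aldol condensation of the methyl ketone enolate with the non-enolisable aldehyde, the E1cB dehydration giving the conjugated E-enone; the aryl bromide is inert to aqueous hydroxide at room temperature.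

Step 2
Reactants: 3 (E)-3-(3-bromo-4-methoxyphenyl)-1-(2,6-dihydroxy-4-methoxyphenyl)prop-2-en-1-one
Product: 5 2-(3-bromo-4-methoxyphenyl)-5-hydroxy-7-methoxy-4H-chromen-4-one, via flavanone 4 (not isolated)
Conditions: I2 (10 mol %), DMSO, 125 °C
Reagents that add atoms: none
Why: Iodine-catalysed oxidative cyclisation of a 2'-hydroxychalcone (oxa-Michael closure to racemic flavanone 4, alpha-iodination and loss of HI, which DMSO reoxidises to I2), so the C2 stereocentre of 4 is erased and any 4 already present in crude 3 converges on the same flavone; the second, chelated hydroxyl remains as 5-OH.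

Step 3
Reactants: 5 2-(3-bromo-4-methoxyphenyl)-5-hydroxy-7-methoxy-4H-chromen-4-one
Product: 6 5-hydroxy-7-methoxy-2-[4-methoxy-3-(4,4,5,5-tetramethyl-1,3,2-dioxaborolan-2-yl)phenyl]-4H-chromen-4-one
Conditions: B2pin2 (1.3 equiv), Pd(dppf)Cl2 (5 mol %), KOAc (3 equiv), 1,4-dioxane, 90 °C
Reagents that add atoms: bis(pinacolato)diboron, CC1(C)OB(OC1(C)C)B1OC(C)(C)C(C)(C)O1
Why: Miyaura borylation (oxidative addition of the aryl bromide to zerovalent palladium, acetate-assisted transmetalation from the diboron); the weak base leaves the hydrogen-bonded 5-OH unprotected, which saves a protection and a deprotection.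

Step 4
Reactants: 7 acacetin (5,7-dihydroxy-2-(4-methoxyphenyl)-4H-chromen-4-one)
Product: 8 5,7-bis(methoxymethoxy)-2-(4-methoxyphenyl)-4H-chromen-4-one
Conditions: NaH (3 equiv), MOMCl (3 equiv), DMF, 0 °C to rt
Reagents that add atoms: chloromethyl methyl ether, COCCl
Why: Williamson-type O-alkylation of both phenoxides, the strong base being needed to break the 5-OH to C4=O hydrogen bond; capping O5 is what steers the next step to C8.

Step 5
Reactants: 8 5,7-bis(methoxymethoxy)-2-(4-methoxyphenyl)-4H-chromen-4-one
Product: 9 8-iodo-5,7-bis(methoxymethoxy)-2-(4-methoxyphenyl)-4H-chromen-4-one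
Conditions: NIS (1.1 equiv), DMF, rt, dark
Reagents that add atoms: N-iodosuccinimide, O=C1CCC(=O)N1I
Why: Electrophilic aromatic iodination under neutral conditions that spare the acetals; in 5,7-di-O-alkylflavones ring A is substituted at C8, because C6 is wedged between two alkoxy groups, and this is the known outcome for N-iodosuccinimide.

Step 6
Reactants: 9 8-iodo-5,7-bis(methoxymethoxy)-2-(4-methoxyphenyl)-4H-chromen-4-one; 6 5-hydroxy-7-methoxy-2-[4-methoxy-3-(4,4,5,5-tetramethyl-1,3,2-dioxaborolan-2-yl)phenyl]-4H-chromen-4-one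
Product: 10 8-[5-(5-hydroxy-7-methoxy-4-oxo-4H-chromen-2-yl)-2-methoxyphenyl]-5,7-bis(methoxymethoxy)-2-(4-methoxyphenyl)-4H-chromen-4-one
Conditions: Pd(OAc)2 (5 mol %), SPhos (10 mol %), K3PO4 (4 equiv), 1,4-dioxane/H2O 5:1, 90 °C
Reagents that add atoms: none
Why: Suzuki–Miyaura coupling of an 8-iodoflavone with a 3'-boronate flavone, the established way to 3',8''-biflavones; the bulky electron-rich biarylphosphine is chosen for the tri-ortho-substituted biaryl, and acetals, pyranones and the chelated 5-OH tolerate aqueous phosphate.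

Step 7
Reactants: 10 8-[5-(5-hydroxy-7-methoxy-4-oxo-4H-chromen-2-yl)-2-methoxyphenyl]-5,7-bis(methoxymethoxy)-2-(4-methoxyphenyl)-4H-chromen-4-one
Product: 11 sciadopitysin (5,7-dihydroxy-8-[5-(5-hydroxy-7-methoxy-4-oxo-4H-chromen-2-yl)-2-methoxyphenyl]-2-(4-methoxyphenyl)-4H-chromen-4-one)
Conditions: 3 M aq HCl, MeOH/THF, 50 °C
Reagents that add atoms: none
Why: Acid-catalysed acetal exchange removes both methoxymethyl groups under conditions too mild to touch aryl methyl ethers, and methanol carries the formaldehyde away as dimethoxymethane so that none is present when the electron-rich ring A is later heated in acid; 11 can be checked against the natural product.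

Step 8
Reactants: 11 sciadopitysin
Product: 13 5,7-dihydroxy-6-[5-(5-hydroxy-7-methoxy-4-oxo-4H-chromen-2-yl)-2-methoxyphenyl]-2-(4-methoxyphenyl)-4H-chromen-4-one (target), via ring-opened 1,3-diketone 12 (not isolated)
Conditions: 3 M aq H2SO4/AcOH 1:3, 110 °C, Ar; chromatographic separation, recovered 11 resubmitted
Reagents that add atoms: none
Why: Protonation of the C4'' carbonyl lets water add at C2'', the O1''–C2'' bond breaks, and the 1,3-diketone 12 results, whose aryl ketone carbon on C4a'' is flanked by two ortho hydroxyls (the former O1'' and the 5''-OH). After rotation about the C4a''–C4'' bond the former 5''-hydroxyl adds to the anisoyl carbonyl in a 6-exo-trig closure, and dehydration restores a 4-pyranone whose new O–C2'' bond leaves the biaryl carbon at C6. This is a Wessely–Moser rearrangement, whose closest known cases are the acid-mediated 8-to-6 isomerisations of 8-C-glycosyl- and 8-aryl-5,7-dihydroxyflavones, 8-linked biflavones included. No stereocentre is formed. The step needs closure through the 5''-oxygen and not return through the former O1''; the process is reversible, and the hydroxyl next to C6''–H is less encumbered than the one next to the biaryl carbon, so the 6-linked isomer should accumulate while unchanged 11 is recycled. The 5-hydroxy-7-methoxy half may open too, but both of its closures give the same flavone, and the non-nucleophilic sulfate medium should spare the three aryl methyl ethers.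

Compound list
1 | 2',6'-dihydroxy-4'-methoxyacetophenone | CC(=O)c1c(O)cc(OC)cc1O | starting material
2 | 3-bromo-4-methoxybenzaldehyde | COc1ccc(C=O)cc1Br | starting material
3 | (E)-3-(3-bromo-4-methoxyphenyl)-1-(2,6-dihydroxy-4-methoxyphenyl)prop-2-en-1-one | COc1cc(O)c(C(=O)/C=C/c2ccc(OC)c(Br)c2)c(O)c1 | intermediate
4 | racemic 2-(3-bromo-4-methoxyphenyl)-5-hydroxy-7-methoxychroman-4-one (flavanone, not isolated) | COc1cc(O)c2c(c1)OC(c1ccc(OC)c(Br)c1)CC2=O | intermediate
5 | 2-(3-bromo-4-methoxyphenyl)-5-hydroxy-7-methoxy-4H-chromen-4-one | COc1cc(O)c2c(c1)oc(-c1ccc(OC)c(Br)c1)cc2=O | intermediate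
6 | 5-hydroxy-7-methoxy-2-[4-methoxy-3-(4,4,5,5-tetramethyl-1,3,2-dioxaborolan-2-yl)phenyl]-4H-chromen-4-one | COc1cc(O)c2c(c1)oc(-c1ccc(OC)c(B3OC(C)(C)C(C)(C)O3)c1)cc2=O | intermediate
7 | acacetin | COc1ccc(-c2cc(=O)c3c(O)cc(O)cc3o2)cc1 | starting material
8 | 5,7-bis(methoxymethoxy)-2-(4-methoxyphenyl)-4H-chromen-4-one | COCOc1cc(OCOC)c2c(c1)oc(-c1ccc(OC)cc1)cc2=O | intermediate
9 | 8-iodo-5,7-bis(methoxymethoxy)-2-(4-methoxyphenyl)-4H-chromen-4-one | COCOc1cc(OCOC)c2c(c1I)oc(-c1ccc(OC)cc1)cc2=O | intermediate
10 | 8-[5-(5-hydroxy-7-methoxy-4-oxo-4H-chromen-2-yl)-2-methoxyphenyl]-5,7-bis(methoxymethoxy)-2-(4-methoxyphenyl)-4H-chromen-4-one | COCOc1cc(OCOC)c2c(c1-c1cc(-c3cc(=O)c4c(O)cc(OC)cc4o3)ccc1OC)oc(-c1ccc(OC)cc1)cc2=O | intermediate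
11 | sciadopitysin (8''-linked isomer, precursor of the key step) | COc1ccc(-c2cc(=O)c3c(O)cc(O)c(-c4cc(-c5cc(=O)c6c(O)cc(OC)cc6o5)ccc4OC)c3o2)cc1 | intermediate
12 | 1-{2,4,6-trihydroxy-3-[5-(5-hydroxy-7-methoxy-4-oxo-4H-chromen-2-yl)-2-methoxyphenyl]phenyl}-3-(4-methoxyphenyl)propane-1,3-dione (not isolated) | COc1ccc(C(=O)CC(=O)c2c(O)cc(O)c(-c3cc(-c4cc(=O)c5c(O)cc(OC)cc5o4)ccc3OC)c2O)cc1 | intermediate
13 | 5,7-dihydroxy-6-[5-(5-hydroxy-7-methoxy-4-oxo-4H-chromen-2-yl)-2-methoxyphenyl]-2-(4-methoxyphenyl)-4H-chromen-4-one | COc1ccc(-c2cc(=O)c3c(O)c(-c4cc(-c5cc(=O)c6c(O)cc(OC)cc6o5)ccc4OC)c(O)cc3o2)cc1 | target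

Total step count: 8. Longest linear sequence: 6 steps (steps 1, 2, 3, 6, 7, 8); the acacetin branch (steps 4, 5) joins at step 6.

Steps most likely to fail

Step 8. The pyranone may open too slowly at temperatures that the methyl ethers tolerate, the equilibration may stall with much 8-linked material left, and slow O-demethylation may erode the mass balance on recycling. The fallback builds the 6-linked biaryl directly by known chemistry and sets out from acacetin 7. Selective alkylation of the non-chelated 7-hydroxyl (MOMCl, iPr2NEt, CH2Cl2) should give 7-O-(methoxymethyl)acacetin F1. With the 5-hydroxyl free, NIS in DMF iodinates ortho to it at C6 and should give the 6-iodide F2. Suzuki–Miyaura coupling of F2 with boronate 6 under the conditions of step 6 should give the 6''-linked mono-acetal biflavone F3. HCl in MeOH/THF as in step 7 then removes the acetal, and the fallback comes back to the route at target 13.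

Step 6. Oxidative addition and reductive elimination at the hindered, electron-rich C8–I bond may be slow, so that protodeboronation of the ortho-methoxy arylboronate and hydrodeiodination compete; poor solubility of both flavones may make this worse. The fallback forms the biaryl bond with a small partner and builds the second flavone afterwards; it sets out from iodide 9. Coupling of 9 with commercial 5-formyl-2-methoxyphenylboronic acid in excess (Pd(OAc)2, SPhos, K3PO4, dioxane/H2O) should give the biaryl aldehyde F4. Claisen–Schmidt condensation of F4 with acetophenone 1 (KOH, EtOH, rt) should give the chalcone F5; should hydroxide open the bis-acetal pyranone, it can only reclose to the same flavone on acidification. Oxidative cyclisation of F5 (I2 cat., DMSO, 120 °C) closes the second pyranone, and the fallback comes back to the route at 10. Acetal loss in this last operation would only anticipate step 7.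

Step 1. The doubly deprotonated dihydroxyacetophenone may enolise and condense sluggishly, so that Cannizzaro consumption of the aldehyde and incomplete conversion lower the throughput. The fallback replaces the aldol route by an acylation route and sets out from acetophenone 1. Commercial 3-bromo-4-methoxybenzoic acid is converted with (COCl)2 and catalytic DMF into 3-bromo-4-methoxybenzoyl chloride F6. Compound 1 is treated with LiHMDS (4 equiv, THF, −78 °C) and its polylithiated form is C-acylated with F6 to give the 1,3-diketone F7. Cyclodehydration of F7 (cat. H2SO4, AcOH, 95 °C) gives the bromoflavone, and the fallback comes back to the route at 5.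

Further compounds
F1 | step 8 | 5-hydroxy-7-(methoxymethoxy)-2-(4-methoxyphenyl)-4H-chromen-4-one | COCOc1cc(O)c2c(c1)oc(-c1ccc(OC)cc1)cc2=O
F2 | step 8 | 5-hydroxy-6-iodo-7-(methoxymethoxy)-2-(4-methoxyphenyl)-4H-chromen-4-one | COCOc1cc2oc(-c3ccc(OC)cc3)cc(=O)c2c(O)c1I
F3 | step 8 | 5-hydroxy-6-[5-(5-hydroxy-7-methoxy-4-oxo-4H-chromen-2-yl)-2-methoxyphenyl]-7-(methoxymethoxy)-2-(4-methoxyphenyl)-4H-chromen-4-one | COCOc1cc2oc(-c3ccc(OC)cc3)cc(=O)c2c(O)c1-c1cc(-c2cc(=O)c3c(O)cc(OC)cc3o2)ccc1OC
F4 | step 6 | 3-[5,7-bis(methoxymethoxy)-2-(4-methoxyphenyl)-4-oxo-4H-chromen-8-yl]-4-methoxybenzaldehyde | COCOc1cc(OCOC)c2c(c1-c1cc(C=O)ccc1OC)oc(-c1ccc(OC)cc1)cc2=O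
F5 | step 6 | 8-{5-[(E)-3-(2,6-dihydroxy-4-methoxyphenyl)-3-oxoprop-1-en-1-yl]-2-methoxyphenyl}-5,7-bis(methoxymethoxy)-2-(4-methoxyphenyl)-4H-chromen-4-one | COCOc1cc(OCOC)c2c(c1-c1cc(/C=C/C(=O)c3c(O)cc(OC)cc3O)ccc1OC)oc(-c1ccc(OC)cc1)cc2=O
F6 | step 1 | 3-bromo-4-methoxybenzoyl chloride | COc1ccc(C(Cl)=O)cc1Br
F7 | step 1 | 1-(3-bromo-4-methoxyphenyl)-3-(2,6-dihydroxy-4-methoxyphenyl)propane-1,3-dione | COc1cc(O)c(C(=O)CC(=O)c2ccc(OC)c(Br)c2)c(O)c1
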